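**Retrosynthetic overview**

1. Feature: the pyran ring of the target consists of the aryl oxygen, C4, C5, C1′ and two arene carbons. C4 carries that oxygen and is bonded to C5, C5 is α to the benzylic carbon C1′, and C4–C5 is also the fusion bond to the nine-membered carbocycle (C1–C9). The pyran is therefore a reduced, C4-methylated chromone whose C4–C5 bond can come from an O-to-C acyl shift.
2. Target 30 ⇐ chromone 20 (nine-membered ring fused at C4–C5, C8 as dioxolane, phenols as benzyl ethers) by late introduction of C4–CH3, C1′–Ph/H, C8=CH2 and the two formyl groups.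
3. Chromone 20 ⇐ 13-membered aryl ester lactone 18 (ring atoms C1′, C5, C6, C7, C8, C9, C1, C2, C3, C4, O and two arene carbons) by a transannular Baker–Venkataraman shift (C4–C5) and cyclodehydration (O–C4). The nine-membered carbocycle and the pyranone arise together by ring contraction.
4. Lactone 18 ⇐ seco acid 16 (macrolactonisation) ⇐ acetophenone 11 + cyclobutyl vinyl ketone 9 (C5–C6 by Mukaiyama–Michael addition).
5. Vinyl ketone 9 ⇐ enantioselective cyclohexenone–isobutylene [2+2] adduct 4 by ozonolytic cleavage of C8–C4. Ring order: cyclobutane, then 13-membered lactone, then nine-membered carbocycle plus pyranone.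

Key step: step 11

**Remarks on the chemistry (assumptions)**

- Caryophyllane numbering is used throughout: C1/C9 cyclobutane methines, C11 the CMe2 carbon, C4 the O-bearing quaternary carbon, C5 its ring neighbour, C8 the methylene-bearing carbon, C1′ the benzylic carbon.
- The target is (1S,4S,5R,9R,1′R). Its cyclobutane is antipodal to that of natural (−)-β-caryophyllene, so the cyclobutane is built de novo; the enantiomer of the photocatalyst in step 1 is chosen so that C6 of adduct 4 is S.
- The phenols are carried as benzyl ethers so that they can be freed by hydrogenolysis before the C8 methylene group exists.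

**Route**

Step 1
Reactants: 1 2-cyclohexen-1-one; 2 isobutylene
Product: 4 (1S,6S)-7,7-dimethylbicyclo[4.2.0]octan-2-one, via trans-fused photoadduct 3 (not isolated)
Conditions: 2 (excess), AlBr3-activated chiral B-aryl oxazaborolidine from an α,α-diarylprolinol (50 mol%), hν (366 nm), CH2Cl2, −78 °C; then basic Al2O3, CH2Cl2, rt
Reagents that add atoms: none
Why: Lewis-acid-catalysed enantioselective intermolecular [2+2] photocycloaddition, in which the chiral AlBr3–oxazaborolidine complex activates the enone chromophore and shields one face so that C6 is set as S, with head-to-tail regiochemistry (CMe2 on the enone β-carbon); alumina then epimerises the α-carbon C1 of trans-fused 3 to the more stable cis-fused ketone 4 without touching C6.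

Step 2
Reactants: 4 cis-fused ketone
Product: 5 (1S,6S)-7,7-dimethyl-2-(trimethylsilyloxy)bicyclo[4.2.0]oct-2-ene
Conditions: LiN(i-Pr)2, THF, −78 °C; Me3SiCl, Et3N
Reagents that add atoms: chlorotrimethylsilane, C[Si](C)(C)Cl
Why: Kinetic deprotonation takes place at the C3 methylene and not at the cyclobutane-bound C1–H, and O-silylation gives the regiodefined silyl enol ether without affecting a stereocentre.

Step 3
Reactants: 5 silyl enol ether
Product: 7 (1S,2S)-2-(3-methoxy-3-oxopropyl)-3,3-dimethylcyclobutane-1-carboxylic acid, via methoxy hydroperoxide 6 (not isolated)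
Conditions: O3, CH2Cl2–MeOH, NaHCO3, −78 °C; then Ac2O, Et3N, CH2Cl2, 0 °C → rt; aqueous work-up
Reagents that add atoms: ozone, [O-][O+]=O; methanol, CO
Why: Ozonolysis of the silyl enol ether cleaves the C2–C3 bond (caryophyllane C8–C4) into a silyl ester at C8, freed as the acid by methanol, and a carbonyl oxide at C4 that methanol traps as hydroperoxide 6, which Ac2O/Et3N dehydrates to the methyl ester (unsymmetrical ozonolysis work-up), so the two termini are differentiated and both ring stereocentres are kept.

Step 4
Reactants: 7 cis acid ester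
Product: 9 methyl 3-[(1S,2S)-4,4-dimethyl-2-(prop-2-enoyl)cyclobutyl]propanoate, via acid chloride 8 (not isolated)
Conditions: (COCl)2, DMF (cat.), CH2Cl2, 0 °C → rt; then Bu3SnCH=CH2, Pd(PPh3)4 (cat.), THF, 50 °C
Reagents that add atoms: tributyl(vinyl)stannane, C=C[Sn](CCCC)(CCCC)CCCC
Why: Stille acylation of the acid chloride gives the vinyl ketone (C8 with C7=C6) under neutral conditions that leave the methyl ester alone; partial epimerisation at C9 would be harmless because C9 is equilibrated in step 7.

Step 5
Reactants: 10 2',4',6'-trihydroxyacetophenone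
Product: 11 1-[2,4-bis(benzyloxy)-6-hydroxyphenyl]ethan-1-one
Conditions: BnBr (2.1 equiv), K2CO3, DMF, rt
Reagents that add atoms: benzyl bromide, BrCc1ccccc1
Why: Williamson etherification in which the hydroxyl hydrogen-bonded to the acetyl group is the least reactive and stays free.

Step 6
Reactants: 11 dibenzyl acetophenone; 9 vinyl ketone
Product: 13 methyl 3-[(1S,2S)-2-{5-[2,4-bis(benzyloxy)-6-hydroxyphenyl]-5-oxopentanoyl}-4,4-dimethylcyclobutyl]propanoate, via bis-silyl enol ether 12 (not isolated)
Conditions: 11, LiN(SiMe3)2 (2.2 equiv), Me3SiCl, THF, −78 → 0 °C; then 9, Sc(OTf)3 (10 mol%), CH2Cl2, −78 °C; 1 M HCl–THF work-up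
Reagents that add atoms: none
Why: Mukaiyama–Michael addition of the aryl ketone silyl enol ether to the Lewis-acid-activated vinyl ketone forms C5–C6 without a basic enolate that would polymerise the enone, and the acidic work-up frees the phenol and both ketones.

Step 7
Reactants: 13 cis 1,5-diketone
Product: 14 methyl 3-[(1S,2R)-2-{5-[2,4-bis(benzyloxy)-6-hydroxyphenyl]-5-oxopentanoyl}-4,4-dimethylcyclobutyl]propanoate
Conditions: NaOMe, MeOH, rt; AcOH quench
Reagents that add atoms: none
Why: Base-mediated epimerisation through the C8 enolate sets C9 relative to the fixed centre C1 and should strongly favour the trans-1,2-disubstituted cyclobutane (thermodynamic control); the aryl ketone is present as its unreactive phenoxide and the ester is degenerate towards methoxide.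

Step 8
Reactants: 14 trans 1,5-diketone
Product: 15 methyl 3-[(1S,2R)-2-{2-[4-(2,4-bis(benzyloxy)-6-hydroxyphenyl)-4-oxobutyl]-1,3-dioxolan-2-yl}-4,4-dimethylcyclobutyl]propanoate
Conditions: Me3SiOCH2CH2OSiMe3, Me3SiOTf (cat.), CH2Cl2, −78 → −20 °C; pyridine; aqueous NaHCO3
Reagents that add atoms: 1,2-bis(trimethylsilyloxy)ethane, C[Si](C)(C)OCCO[Si](C)(C)C
Why: Noyori ketalisation is selective for the dialkyl ketone C8 because the hydrogen-bonded, doubly ortho-substituted aryl ketone C1′ is inert, and it locks C9 as trans and removes the C7/C9 α-protons ahead of the key step.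

Step 9
Reactants: 15 ketal ester
Product: 16 3-[(1S,2R)-2-{2-[4-(2,4-bis(benzyloxy)-6-hydroxyphenyl)-4-oxobutyl]-1,3-dioxolan-2-yl}-4,4-dimethylcyclobutyl]propanoic acid
Conditions: LiOH, THF–MeOH–H2O, rt; then 1 M HCl to pH 4, 0 °C
Reagents that add atoms: lithium hydroxide, [Li+].[OH-]
Why: Saponification of the unhindered methyl ester; the ketal survives the brief, cold and mildly acidic work-up.

Step 10
Reactants: 16 seco acid
Product: 18 13-membered aryl ester macrolactone, via mixed anhydride 17 (not isolated)
Conditions: 2,4,6-Cl3C6H2COCl, Et3N, THF, rt; then slow addition to DMAP, PhMe, 80 °C (high dilution)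
Reagents that add atoms: none
Why: Yamaguchi macrolactonisation, in which DMAP transfers the C4 acyl group to the phenol; the arene, the ketone and the trans-cyclobutane limit the freedom of the chain, and a 13-membered ring is large enough to close without serious strain.

Step 11
Reactants: 18 macrolactone
Product: 20 chromone fused to the nine-membered carbocycle, via β-diketone 19 (not isolated)
Conditions: LiN(SiMe3)2 (2.5 equiv), THF, −78 → 0 °C; AcOH; then TsOH·H2O (10 mol%), PhH, reflux, Dean–Stark
Reagents that add atoms: none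
Why: Proposed new method: LiN(SiMe3)2 deprotonates the C5 methylene of the aryl ketone (C8 is a ketal, so it is the only ketone α-position), the enolate carbon attacks the lactone carbonyl C4 through the six-membered array C5–C1′–C(aryl)–C(aryl)–O–C4, the tetrahedral intermediate expels the phenoxide, and the second equivalent of base turns 2-aroylcyclononanone 19 into its stabilised diketonate, which drives the transfer. The closest known reaction is the Baker–Venkataraman rearrangement of open-chain 2-acyloxyaryl ketones followed by acid cyclodehydration to chromones; new here is that donor and acceptor are also joined by the C6–C3 chain, so the acyl shift contracts a 13-membered lactone. The nine-membered carbocycle is closed by this transannular C4–C5 bond formation (6-exo-trig attack of the enolate on the ester carbonyl, not an end-to-end cyclisation: the entropic cost was paid in the lactonisation and the ring strain is offset by phenoxide release and diketonate formation). The pyranone is closed by 6-exo-trig addition of the liberated phenol to the C4 ketone and TsOH-catalysed loss of water, which takes C4 and C5 into the chromone and creates no stereocentre, while C1 and C9 are untouched because C8 is a ketal. The selectivity needed is enolisation at C5 and not at the ester α-carbon C3; it rests on the faster deprotonation of the ketone at −78 °C, on the six-membered geometry of the transfer, and on proton transfer from any C3 enolate to C5 before it can lose phenoxide, and azeotropic removal of water keeps the dioxolane intact.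

Step 12
Reactants: 20 chromone
Product: 23 (4S,5S)-4-methyl chromanone, via benzopyrylium triflate 21 (not isolated), via silyl enol ether 22 (not isolated)
Conditions: Me3SiOTf (1.1 equiv), CH2Cl2, rt; then MeMgBr, CuBr·SMe2 (20 mol%), THF, −78 °C; then K2CO3, MeOH, rt
Reagents that add atoms: methylmagnesium bromide, C[Mg]Br
Why: Silyl triflate activation gives the 4-silyloxybenzopyrylium salt 21, to which the methylcopper reagent adds at C4 (conjugate addition to an activated chromone), expected on the face of the pyrylium plane not covered by the C1–C2/C7–C8 loop of the nine-membered ring; methanolysis of 22 and mild base equilibration at C5 (α to C1′) should place H5 anti to the C4 methyl group (trans ring fusion, both nine-ring bonds pseudo-equatorial).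

Step 13
Reactants: 23 chromanone
Product: 24 tertiary C1′ carbinol (1′R)
Conditions: PhLi, CeCl3, THF, −78 °C; NH4Cl (aq)
Reagents that add atoms: phenyllithium, [Li]c1ccccc1
Why: Organocerium 1,2-addition to the hindered, enolisable ketone (low basicity suppresses enolisation and pyran opening), with phenyl expected anti to the axial C4 methyl group; the C1′ configuration is of no consequence because the centre is ionised in step 14.

Step 14
Reactants: 24 carbinol
Product: 25 (1S,4S,5R,9R,1′R)-4-phenylchroman bis(benzyl ether) with C8 dioxolane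
Conditions: Et3SiH (5 equiv), CF3CO2H (3 equiv), CH2Cl2, −78 → −20 °C
Reagents that add atoms: none
Why: Ionic hydrogenation, in which the doubly benzylic tertiary alcohol ionises to a cation stabilised by the dialkoxyaryl and phenyl groups and Et3SiH delivers hydride to the face anti to the axial C4 methyl group and to the C5–C6 bond, so that H1′ ends cis to H5 as in the target; at low temperature the dioxolane is not expected to be reduced, and its hydrolysis would be harmless.

Step 15
Reactants: 25 4-phenylchroman bis(benzyl ether)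
Product: 27 5,7-dihydroxy C8 ketone, via debenzylated ketal 26 (not isolated)
Conditions: H2 (1 atm), Pd/C, EtOAc–MeOH, rt; filter; then 1 M HCl, THF, rt
Reagents that add atoms: water, O
Why: Hydrogenolysis of the two aryl benzyl ethers, possible because no alkene is present yet, followed by acid hydrolysis of the dioxolane; no stereocentre is involved and trans C9 is the stable arrangement next to the freed ketone.

Step 16
Reactants: 27 diol ketone
Product: 28 8-methylene diol
Conditions: Ph3PCH3Br, KOt-Bu (excess), THF, 0 → 50 °C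
Reagents that add atoms: methyltriphenylphosphonium bromide, C[P+](c1ccccc1)(c1ccccc1)c1ccccc1.[Br-]
Why: Wittig methylenation of the C8 ketone with excess ylide; the phenols are carried as inert phenoxides and C9 stays in its thermodynamically preferred trans configuration.

Step 17
Reactants: 28 methylene diol
Product: 30 Psidial A, via bis-iminium salt 29 (not isolated)
Conditions: POCl3, DMF, MeCN, 0 °C → rt; then H2O, 40 °C
Reagents that add atoms: N,N-dimethylformamide, CN(C)C=O; water, O
Why: Twofold Vilsmeier–Haack formylation at the two free positions of the phloroglucinol-type ring, each activated by three oxygen substituents, under conditions mild enough for the 1,1-disubstituted alkene, with hydrolysis of bis-iminium salt 29 giving the dialdehyde.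

**Compound list**

1 | 2-cyclohexen-1-one | O=C1C=CCCC1 | starting material
2 | isobutylene (2-methylpropene) | CC(C)=C | starting material
3 | (1R,6S)-7,7-dimethylbicyclo[4.2.0]octan-2-one (trans-fused photoadduct) | O=C1CCC[C@@H]2C(C)(C)C[C@@H]12 | intermediate
4 | (1S,6S)-7,7-dimethylbicyclo[4.2.0]octan-2-one (cis-fused) | O=C1CCC[C@@H]2C(C)(C)C[C@H]12 | intermediate
5 | (1S,6S)-7,7-dimethyl-2-(trimethylsilyloxy)bicyclo[4.2.0]oct-2-ene | C[Si](C)(C)OC1=CCC[C@@H]2C(C)(C)C[C@H]12 | intermediate
6 | (1S,2S)-2-(3-hydroperoxy-3-methoxypropyl)-3,3-dimethylcyclobutane-1-carboxylic acid (both epimers at the peroxyacetal carbon) | COC(OO)CC[C@@H]1C(C)(C)C[C@@H]1C(=O)O | intermediate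
7 | (1S,2S)-2-(3-methoxy-3-oxopropyl)-3,3-dimethylcyclobutane-1-carboxylic acid (cis) | COC(=O)CC[C@@H]1C(C)(C)C[C@@H]1C(=O)O | intermediate
8 | methyl 3-[(1S,2S)-2-(chlorocarbonyl)-4,4-dimethylcyclobutyl]propanoate | COC(=O)CC[C@@H]1C(C)(C)C[C@@H]1C(=O)Cl | intermediate
9 | methyl 3-[(1S,2S)-4,4-dimethyl-2-(prop-2-enoyl)cyclobutyl]propanoate (cis) | COC(=O)CC[C@@H]1C(C)(C)C[C@@H]1C(=O)C=C | intermediate
10 | 2',4',6'-trihydroxyacetophenone | CC(=O)c1c(O)cc(O)cc1O | starting material
11 | 1-[2,4-bis(benzyloxy)-6-hydroxyphenyl]ethan-1-one | CC(=O)c1c(O)cc(OCc2ccccc2)cc1OCc1ccccc1 | intermediate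
12 | {1-[2,4-bis(benzyloxy)-6-(trimethylsilyloxy)phenyl]ethenyloxy}trimethylsilane | C=C(O[Si](C)(C)C)c1c(O[Si](C)(C)C)cc(OCc2ccccc2)cc1OCc1ccccc1 | intermediate
13 | methyl 3-[(1S,2S)-2-{5-[2,4-bis(benzyloxy)-6-hydroxyphenyl]-5-oxopentanoyl}-4,4-dimethylcyclobutyl]propanoate (cis) | COC(=O)CC[C@@H]1C(C)(C)C[C@@H]1C(=O)CCCC(=O)c1c(O)cc(OCc2ccccc2)cc1OCc1ccccc1 | intermediate
14 | methyl 3-[(1S,2R)-2-{5-[2,4-bis(benzyloxy)-6-hydroxyphenyl]-5-oxopentanoyl}-4,4-dimethylcyclobutyl]propanoate (trans) | COC(=O)CC[C@@H]1C(C)(C)C[C@H]1C(=O)CCCC(=O)c1c(O)cc(OCc2ccccc2)cc1OCc1ccccc1 | intermediate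
15 | methyl 3-[(1S,2R)-2-{2-[4-(2,4-bis(benzyloxy)-6-hydroxyphenyl)-4-oxobutyl]-1,3-dioxolan-2-yl}-4,4-dimethylcyclobutyl]propanoate | COC(=O)CC[C@@H]1C(C)(C)C[C@H]1C1(CCCC(=O)c2c(O)cc(OCc3ccccc3)cc2OCc2ccccc2)OCCO1 | intermediate
16 | 3-[(1S,2R)-2-{2-[4-(2,4-bis(benzyloxy)-6-hydroxyphenyl)-4-oxobutyl]-1,3-dioxolan-2-yl}-4,4-dimethylcyclobutyl]propanoic acid (seco acid) | OC(=O)CC[C@@H]1C(C)(C)C[C@H]1C1(CCCC(=O)c2c(O)cc(OCc3ccccc3)cc2OCc2ccccc2)OCCO1 | intermediate
17 | mixed anhydride of 16 with 2,4,6-trichlorobenzoic acid | O=C(OC(=O)CC[C@@H]1C(C)(C)C[C@H]1C1(CCCC(=O)c2c(O)cc(OCc3ccccc3)cc2OCc2ccccc2)OCCO1)c1c(Cl)cc(Cl)cc1Cl | intermediate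
18 | 13-membered aryl ester macrolactone, (1S,9R): ring C1′(=O)–C5H2–C6H2–C7H2–C8(dioxolane)–C9–C1–C2H2–C3H2–C4(=O)–O–aryl, trans-cyclobutane, aryl 3,5-bis(benzyloxy) | O=C1CCCC2(OCCO2)[C@@H]2CC(C)(C)[C@H]2CCC(=O)Oc2cc(OCc3ccccc3)cc(OCc3ccccc3)c21 | intermediate
19 | (1S,9R)-5-[2,4-bis(benzyloxy)-6-hydroxybenzoyl]-8,8-(ethylenedioxy)caryophyllan-4-one skeleton without the C4 and C8 methyl carbons (2-aroylcyclononanone; C5 enolisable, not defined) | O=C(c1c(O)cc(OCc2ccccc2)cc1OCc1ccccc1)C1CCC2(OCCO2)[C@@H]2CC(C)(C)[C@H]2CCC1=O | intermediate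
20 | (1S,9R) chromone fused at C4=C5 to the nine-membered carbocycle, 5,7-bis(benzyloxy) on the chromone, C8 dioxolane | O=c1c2c(OCc3ccccc3)cc(OCc3ccccc3)cc2oc2c1CCC1(OCCO1)[C@@H]1CC(C)(C)[C@H]1CC2 | intermediate
21 | 4-(trimethylsilyloxy)benzopyrylium triflate of 20 | C[Si](C)(C)Oc1c2c(OCc3ccccc3)cc(OCc3ccccc3)cc2[o+]c2c1CCC1(OCCO1)[C@@H]1CC(C)(C)[C@H]1CC2.[O-]S(=O)(=O)C(F)(F)F | intermediate
22 | (1S,4S,9R) C1′ trimethylsilyl enol ether (C1′=C5) with quaternary C4 methyl | C[Si](C)(C)OC1=C2CCC3(OCCO3)[C@@H]3CC(C)(C)[C@H]3CC[C@]2(C)Oc2cc(OCc3ccccc3)cc(OCc3ccccc3)c21 | intermediate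
23 | (1S,4S,5S,9R) 4-methyl chromanone (C1′ ketone, H5 anti to C4–CH3), bis(benzyl ether), C8 dioxolane | O1CCOC12CC[C@@H]3C(=O)c4c(OCc5ccccc5)cc(OCc5ccccc5)cc4O[C@@]3(C)CC[C@H]3[C@H]2CC3(C)C | intermediate
24 | (1S,4S,5R,9R,1′R) C1′ phenyl carbinol (OH syn to C4–CH3) | O1CCOC12CC[C@@H]3[C@@](O)(c4ccccc4)c4c(OCc5ccccc5)cc(OCc5ccccc5)cc4O[C@@]3(C)CC[C@H]3[C@H]2CC3(C)C | intermediate
25 | (1S,4S,5R,9R,1′R) 1′-phenyl chroman, bis(benzyl ether), C8 dioxolane | O1CCOC12CC[C@@H]3[C@H](c4ccccc4)c4c(OCc5ccccc5)cc(OCc5ccccc5)cc4O[C@@]3(C)CC[C@H]3[C@H]2CC3(C)C | intermediate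
26 | (1S,4S,5R,9R,1′R) 1′-phenyl chroman diol, C8 dioxolane | O1CCOC12CC[C@@H]3[C@H](c4ccccc4)c4c(O)cc(O)cc4O[C@@]3(C)CC[C@H]3[C@H]2CC3(C)C | intermediate
27 | (1S,4S,5R,9R,1′R) 1′-phenyl chroman diol, C8 ketone | O=C1CC[C@@H]2[C@H](c3ccccc3)c3c(O)cc(O)cc3O[C@@]2(C)CC[C@H]2[C@H]1CC2(C)C | intermediate
28 | (1S,4S,5R,9R,1′R) 1′-phenyl chroman diol, 8-methylene (bis-deformyl Psidial A) | C=C1CC[C@@H]2[C@H](c3ccccc3)c3c(O)cc(O)cc3O[C@@]2(C)CC[C@H]2[C@H]1CC2(C)C | intermediate
29 | bis(N,N-dimethyliminium) dichloride of 30 | C=C1CC[C@@H]2[C@H](c3ccccc3)c3c(O)c(C=[N+](C)C)c(O)c(C=[N+](C)C)c3O[C@@]2(C)CC[C@H]2[C@H]1CC2(C)C.[Cl-].[Cl-] | intermediate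
30 | Psidial A, (1S,4S,5R,9R,1′R) | C=C1CC[C@@H]2[C@H](c3ccccc3)c3c(O)c(C=O)c(O)c(C=O)c3O[C@@]2(C)CC[C@H]2[C@H]1CC2(C)C | target

**Step count**

Total: 17 steps. Longest linear sequence: 16 steps (steps 1–4 and 6–17, from 2-cyclohexen-1-one); step 5 is the one-step side branch.

**Steps most likely to fail**

1. Step 11 (transannular acyl shift). What may go wrong: deprotonation at the ester α-carbon C3 with loss of phenoxide (ketene formation) and oligomerisation, or failure of the C5 enolate to reach C4 because the tetrahedral intermediate already contains the strained nine-membered ring. Fallback, using only known reactions and no transannular step: it sets out from ketal ester 15 and closes C4–C5 by a samarium Reformatsky-type aldol cyclisation, a ring closure with a good record for eight- and nine-membered carbocycles. Ester 15 is treated with LiN(SiMe3)2 and t-BuMe2SiCl to give the bis-silyl compound F1 (aryl silyl ether and C1′ silyl enol ether). The ester is reduced with i-Bu2AlH at −78 °C to the aldehyde F2. N-Bromosuccinimide at −78 °C converts the silyl enol ether into the C5 bromo ketone F3, the silyl ether keeping the phenol from displacing the bromide. SmI2 in THF under high dilution forms the samarium enolate at C5, which adds to the C4 aldehyde and gives the nine-membered hydroxy ketone F4. Dess–Martin periodinane oxidises it to the silyl-protected diketone F5, and Bu4NF frees the phenol to give 19, which is cyclodehydrated with TsOH to 20 as in step 11.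

2. Step 12 (methyl addition at C4). What may go wrong: poor facial discrimination in the methyl transfer to the benzopyrylium ion, because the nine-membered ring gives no assured bias, and partial opening of the pyran during the C5 equilibration. Fallback, which places C4 and C5 under thermodynamic control through reversible C–O bond formation instead of kinetic C–C bond formation: it sets out from chromone 20 and comes back at 23. Step 12 is run as described, and the accompanying diastereomeric chromanone F6 is separated and heated with pyrrolidine in MeOH. This opens the pyran reversibly by retro-oxa-Michael reaction to the 2-aroyl enone F7, which re-closes by oxa-Michael addition of the phenol (the ring-forming step of the Kabbe chromanone synthesis). Repeated separation and equilibration should funnel the material to 23.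

3. Step 14 (ionic hydrogenation at C1′). What may go wrong: loss of a proton from the cation to give the 2H-chromene and unselective re-protonation at C5, hydride delivery to the wrong face, or reductive opening of the dioxolane. Fallback, which replaces carbonyl addition and cationic reduction by cross-coupling and catalytic hydrogenation: it sets out from chromanone 23, bypasses step 13, and comes back at 26. KN(SiMe3)2 and PhNTf2 at −78 °C give the enol triflate F8 (C1′=C5). Suzuki coupling with PhB(OH)2, Pd(PPh3)4 and K3PO4 gives the 4-phenyl-2H-chromene F9. Hydrogenation over Pd/C under pressure adds both hydrogens to the same face of C5=C1′, which guarantees the cis relation of H5 and H1′, expected from the face remote from the pseudo-axial C4 methyl group; it removes both benzyl ethers in the same operation and gives 26, which is hydrolysed to 27 as in step 15.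

**Further compounds**

F1 | step 11 | methyl 3-[(1S,2R)-2-{2-[(3Z)-4-[2,4-bis(benzyloxy)-6-(tert-butyldimethylsilyloxy)phenyl]-4-(tert-butyldimethylsilyloxy)but-3-enyl]-1,3-dioxolan-2-yl}-4,4-dimethylcyclobutyl]propanoate | COC(=O)CC[C@@H]1C(C)(C)C[C@H]1C1(CC/C=C(\O[Si](C)(C)C(C)(C)C)c2c(O[Si](C)(C)C(C)(C)C)cc(OCc3ccccc3)cc2OCc2ccccc2)OCCO1
F2 | step 11 | 3-[(1S,2R)-…cyclobutyl]propanal corresponding to F1 (C4 aldehyde) | O=CCC[C@@H]1C(C)(C)C[C@H]1C1(CC/C=C(\O[Si](C)(C)C(C)(C)C)c2c(O[Si](C)(C)C(C)(C)C)cc(OCc3ccccc3)cc2OCc2ccccc2)OCCO1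
F3 | step 11 | C5 bromo ketone aldehyde, aryl tert-butyldimethylsilyl ether (both C5 epimers) | O=CCC[C@@H]1C(C)(C)C[C@H]1C1(CCC(Br)C(=O)c2c(O[Si](C)(C)C(C)(C)C)cc(OCc3ccccc3)cc2OCc2ccccc2)OCCO1
F4 | step 11 | (1S,9R) nine-membered 4-hydroxy-5-aroyl carbocycle, aryl tert-butyldimethylsilyl ether, C8 dioxolane (C4 and C5 not defined) | O=C(c1c(O[Si](C)(C)C(C)(C)C)cc(OCc2ccccc2)cc1OCc1ccccc1)C1CCC2(OCCO2)[C@@H]2CC(C)(C)[C@H]2CCC1O
F5 | step 11 | tert-butyldimethylsilyl ether of diketone 19 (C5 not defined) | O=C(c1c(O[Si](C)(C)C(C)(C)C)cc(OCc2ccccc2)cc1OCc1ccccc1)C1CCC2(OCCO2)[C@@H]2CC(C)(C)[C@H]2CCC1=O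
F6 | step 12 | (1S,4R,5R,9R) chromanone, the C4/C5 diastereomer of 23 | O1CCOC12CC[C@H]3C(=O)c4c(OCc5ccccc5)cc(OCc5ccccc5)cc4O[C@]3(C)CC[C@H]3[C@H]2CC3(C)C
F7 | step 12 | (1S,9R) ring-opened 2-aroyl enone: nine-membered ring with C4=C5 double bond (geometry not defined), C4 methyl, C5 2,4-bis(benzyloxy)-6-hydroxybenzoyl, C8 dioxolane | O=C(c1c(O)cc(OCc2ccccc2)cc1OCc1ccccc1)C1=C(C)CC[C@H]2[C@@H](CC2(C)C)C2(CC1)OCCO2
F8 | step 14 | (1S,4S,9R) C1′ enol triflate (C1′=C5) of 23 | O1CCOC12CCC3=C(OS(=O)(=O)C(F)(F)F)c4c(OCc5ccccc5)cc(OCc5ccccc5)cc4O[C@@]3(C)CC[C@H]3[C@H]2CC3(C)C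
F9 | step 14 | (1S,4S,9R) 1′-phenyl-2H-chromene (C1′=C5), bis(benzyl ether), C8 dioxolane | O1CCOC12CCC3=C(c4ccccc4)c4c(OCc5ccccc5)cc(OCc5ccccc5)cc4O[C@@]3(C)CC[C@H]3[C@H]2CC3(C)C
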